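**Plan**

1. Side-chain carbons are numbered C1'–C32' from the quinone-bound CH2. The retrosynthesis cuts C1'–C2' together with the C3' methyl (terminal alkyne + 2-chloromethylmenadione), then C3'–C4' (acetylide on a primary chloride), then the central C17'–C18' bond, then C9'–C10' and C12'–C13' in the saturated half and C20'–C21' and C28'–C29' in the triene half.
2. Forward, fragment A (the saturated half) is built by two Cu-catalysed sp3–sp3 Grignard couplings that line up an (S)-citronellyl unit, an (R)-2-methylpropane-1,3-diyl unit and an (R)-citronellyl-derived C6 unit; its isopropylidene end is then cleaved to the acid and activated as the N-hydroxyphthalimide ester.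
3. Fragment B (the triene half) is built from geranyl bromide by propargylation, terminal allylic oxidation, isopentyl coupling and carboalumination–iodination. After the union, the chloride is exchanged for ethynyl and a one-pot carboalumination/Ni coupling attaches the head; no ring is formed, the naphthoquinone ring system coming from menadione.
4. Stereochemistry: C7' comes from (R)-citronellyl bromide, C11' from (R)-3-bromo-2-methylpropan-1-ol and C15' from (S)-citronellyl bromide, none ever being a reacting or enolisable carbon. The C22' alkene comes from geranyl bromide, C26' from E-selective SeO2 oxidation, C18' and C2' from syn-carboalumination.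
5. Enabling feature: C17' is a CH2 bonded directly to the vinylic CH (C18') of the E-trisubstituted C18'=C19' alkene and is insulated from the C15' stereocenter by C16'. It can therefore be released as a primary radical by loss of CO2 from the one-carbon-longer acid (that carbon is the old citronellyl alkene carbon) and joined to an alkenyl iodide. The electroreducible naphthoquinone ring is kept out of this step, and a primary chloride at C4' holds the place of the head.

Key step: step 14

Remark: both enantiomers of citronellyl bromide and (R)-3-bromo-2-methylpropan-1-ol are taken as commercial, enantiomerically enriched materials; their enantiomeric purity limits the diastereomeric purity of the chain.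

**Route**

Step 1
Reactants: 1 (2R)-3-bromo-2-methylpropan-1-ol
Product: 2 (2R)-1-bromo-3-chloro-2-methylpropane
Conditions: PPh3, N-chlorosuccinimide, CH2Cl2, 0 °C to rt
Reagents that add atoms: N-chlorosuccinimide, O=C1CCC(=O)N1Cl
Why: Appel-type chlorination displaces the alkoxyphosphonium ion at the primary carbinol carbon by SN2, while the stereocenter is not a reacting carbon and the β-branched C–Br bond should not exchange under these neutral conditions.

Step 2
Reactants: 3 (6S)-8-bromo-2,6-dimethyloct-2-ene [(S)-citronellyl bromide]; 2 (2R)-1-bromo-3-chloro-2-methylpropane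
Product: 5 (6R,10S)-11-chloro-2,6,10-trimethylundec-2-ene, via citronellyl Grignard reagent 4 (not isolated)
Conditions: Mg, THF, 40 °C; then 2, Li2CuCl4 (3 mol%), N-methylpyrrolidone (4 equiv), THF, 0 °C to rt
Reagents that add atoms: none
Why: Kochi–Schlosser-type Cu-catalysed sp3–sp3 Grignard cross-coupling substitutes the C–Br bond of 2 and leaves its C–Cl bond alone, and since neither stereocenter is at a reacting carbon the center of 3 becomes C15' and that of 2 becomes C11' unchanged in space.

Step 3
Reactants: 6 (6R)-8-bromo-2,6-dimethyloct-2-ene [(R)-citronellyl bromide]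
Product: 8 (4R)-6-bromo-4-methylhexan-1-ol, via bromo aldehyde 7 (not isolated)
Conditions: O3, CH2Cl2/MeOH (1:1), −78 °C; then NaBH4 (excess), −78 to 0 °C
Reagents that add atoms: ozone, [O-][O+]=O
Why: Ozonolysis of the trisubstituted alkene with reductive borohydride work-up should give the primary alcohol directly, the primary bromide and the remote stereocenter (future C7') being inert to both reagents.

Step 4
Reactants: 8 (4R)-6-bromo-4-methylhexan-1-ol
Product: 9 (3R)-1-bromo-6-chloro-3-methylhexane
Conditions: PPh3, N-chlorosuccinimide, CH2Cl2, 0 °C to rt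
Reagents that add atoms: N-chlorosuccinimide, O=C1CCC(=O)N1Cl
Why: Appel-type chlorination of the primary alcohol gives a bromide/chloride pair of clearly different reactivity without touching the stereocenter.

Step 5
Reactants: 5 (6R,10S)-11-chloro-2,6,10-trimethylundec-2-ene; 9 (3R)-1-bromo-6-chloro-3-methylhexane
Product: 11 (6R,10S,14S)-17-chloro-2,6,10,14-tetramethylheptadec-2-ene, via alkyl Grignard reagent 10 (not isolated)
Conditions: Mg (I2-activated), THF, reflux; then 9, Li2CuCl4 (3 mol%), THF, −20 °C to rt
Reagents that add atoms: none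
Why: In this second Cu-catalysed sp3–sp3 Grignard cross-coupling the reagent made from the primary chloride 5 should displace the unhindered primary bromide of 9 much faster than its primary chloride, which survives as the placeholder for the later alkyne, and no stereocenter is involved.

Step 6
Reactants: 11 (6R,10S,14S)-17-chloro-2,6,10,14-tetramethylheptadec-2-ene
Product: 12 (4R,8S,12S)-15-chloro-4,8,12-trimethylpentadecanoic acid
Conditions: RuCl3·xH2O (3 mol%), NaIO4 (4 equiv), CCl4/MeCN/H2O (2:2:3), rt
Reagents that add atoms: sodium periodate, [Na+].[O-]I(=O)(=O)=O; water, O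
Why: RuO4-mediated oxidative cleavage (Sharpless RuCl3/NaIO4 conditions) of the isopropylidene alkene should give the carboxylic acid and acetone, the C–Cl bond being inert and the nearest stereocenter lying γ to the new carboxyl group where it cannot epimerise.

Step 7
Reactants: 12 (4R,8S,12S)-15-chloro-4,8,12-trimethylpentadecanoic acid
Product: 13 1,3-dioxoisoindolin-2-yl (4R,8S,12S)-15-chloro-4,8,12-trimethylpentadecanoate
Conditions: N-hydroxyphthalimide, N,N'-diisopropylcarbodiimide, DMAP (5 mol%), CH2Cl2, rt
Reagents that add atoms: N-hydroxyphthalimide, O=C1c2ccccc2C(=O)N1O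
Why: Steglich-type carbodiimide esterification should give the redox-active ester under neutral conditions that touch neither the chloride nor the stereocenters.

Step 8
Reactants: 14 (2E)-1-bromo-3,7-dimethylocta-2,6-diene (geranyl bromide); 15 trimethyl(prop-1-yn-1-yl)silane
Product: 17 trimethyl[(5E)-6,10-dimethylundeca-5,9-dien-1-yn-1-yl]silane, via lithiated silylpropyne 16 (not isolated)
Conditions: 15, n-BuLi, THF, −20 °C; then 14, −78 °C to rt
Reagents that add atoms: none
Why: SN2 alkylation of the propargylic lithium reagent at the primary allylic bromide (α-attack) is the standard two-CH2 homologation of prenyl-type bromides and leaves the E-alkene geometry untouched.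

Step 9
Reactants: 17 trimethyl[(5E)-6,10-dimethylundeca-5,9-dien-1-yn-1-yl]silane
Product: 18 (2E,6E)-2,6-dimethyl-11-(trimethylsilyl)undeca-2,6-dien-10-yn-1-ol
Conditions: SeO2 (0.5 equiv), t-BuOOH (2.5 equiv), salicylic acid (0.1 equiv), CH2Cl2, 0 °C to rt
Reagents that add atoms: selenium dioxide, O=[Se]=O; tert-butyl hydroperoxide, CC(C)(C)OO
Why: Sharpless-type SeO2/t-BuOOH allylic oxidation (ene reaction then [2,3]-sigmatropic shift) should attack the most electron-rich and least hindered alkene, the terminal isopropylidene, and deliver the (E)-allylic alcohol that fixes the C26' alkene geometry.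

Step 10
Reactants: 18 (2E,6E)-2,6-dimethyl-11-(trimethylsilyl)undeca-2,6-dien-10-yn-1-ol
Product: 19 [(5E,9E)-11-bromo-6,10-dimethylundeca-5,9-dien-1-yn-1-yl]trimethylsilane
Conditions: CBr4, PPh3, CH2Cl2, −20 to 0 °C
Reagents that add atoms: carbon tetrabromide, BrC(Br)(Br)Br
Why: Appel bromination of the primary allylic alcohol proceeds by SN2 at the carbinol carbon and should give the allylic bromide without transposition or E/Z isomerisation.

Step 11
Reactants: 19 [(5E,9E)-11-bromo-6,10-dimethylundeca-5,9-dien-1-yn-1-yl]trimethylsilane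
Product: 20 trimethyl[(5E,9E)-6,10,14-trimethylpentadeca-5,9-dien-1-yn-1-yl]silane
Conditions: isopentylmagnesium bromide (1.5 equiv), Li2CuCl4 (5 mol%), THF, −78 to 0 °C
Reagents that add atoms: isopentylmagnesium bromide, CC(C)CC[Mg]Br
Why: Cu-catalysed Grignard substitution of the primary allylic bromide should be α-selective, because γ-attack would have to build a quaternary carbon, so the saturated terminal isoprene unit is attached with the E geometry retained.

Step 12
Reactants: 20 trimethyl[(5E,9E)-6,10,14-trimethylpentadeca-5,9-dien-1-yn-1-yl]silane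
Product: 21 (5E,9E)-6,10,14-trimethylpentadeca-5,9-dien-1-yne
Conditions: K2CO3, MeOH, rt
Reagents that add atoms: none
Why: Base-catalysed methanolysis of the C(sp)–Si bond frees the terminal alkyne without affecting the skipped diene.

Step 13
Reactants: 21 (5E,9E)-6,10,14-trimethylpentadeca-5,9-dien-1-yne
Product: 23 (1E,5E,9E)-1-iodo-2,6,10,14-tetramethylpentadeca-1,5,9-triene, via alkenylalane 22 (not isolated)
Conditions: Me3Al (2.5 equiv), Cp2ZrCl2 (0.25 equiv), CH2Cl2, 0 °C to rt; then I2, THF, −30 to 0 °C
Reagents that add atoms: trimethylaluminium, C[Al](C)C; iodine, II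
Why: Negishi Zr-catalysed carboalumination adds methyl and aluminium syn across the terminal alkyne with aluminium on the terminal carbon, and iodinolysis with retention should give the E-alkenyl iodide that carries the C18'=C19' geometry.

Step 14
Reactants: 13 1,3-dioxoisoindolin-2-yl (4R,8S,12S)-15-chloro-4,8,12-trimethylpentadecanoate; 23 (1E,5E,9E)-1-iodo-2,6,10,14-tetramethylpentadeca-1,5,9-triene
Product: 24 (6E,10E,14E,18R,22S,26S)-29-chloro-2,6,10,14,18,22,26-heptamethylnonacosa-6,10,14-triene
Conditions: NiCl2·6H2O (20 mol%), 2,2'-bipyridine (20 mol%), AgNO3 (0.3 equiv), DMF, rt, undivided cell, Mg anode/reticulated vitreous carbon cathode, constant current (about 3 F per mol of 23), 13 in 1.5-fold excess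
Reagents that add atoms: none
Why: Cathodic reduction gives low-valent nickel–bipyridine, which inserts into the C–I bond of 23 with retention of the E geometry, while single-electron reduction of 13 expels phthalimide anion and CO2 to leave the primary C17' radical; the alkenylnickel captures this radical and reductive elimination from the resulting trivalent nickel species forges the C17'(sp3)–C18'(sp2) bond, the Mg anode supplying the electrons. The closest known reaction type is the Ni-electrocatalytic decarboxylative alkenylation of redox-active esters with alkenyl iodides on a silver-nanoparticle-coated cathode, which joins prenyl-type E-alkenyl iodides to primary alkyl acids in polyene terpenoid chains. No ring is closed and no stereocenter is formed: the three methyl stereocenters of 13 lie at least two carbons from the radical site and cannot epimerise, and the only stereochemical demand, retention of the C18'=C19' geometry, should be met because alkenylnickel species of this type do not isomerise. The step needs cross- over homo-coupling and chemoselectivity, which should be secured by the silver deposit formed in situ (it lowers the overpotential so that 13 is not wasted as alkane or dimer), by the inertness of the primary C–Cl bond towards low-valent nickel at rt, and by the absence of any alkene within cyclisation range of the C17' radical.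

Step 15
Reactants: 24 (6E,10E,14E,18R,22S,26S)-29-chloro-2,6,10,14,18,22,26-heptamethylnonacosa-6,10,14-triene
Product: 25 (6S,10R,14R,17E,21E,25E)-6,10,14,18,22,26,30-heptamethylhentriaconta-17,21,25-trien-1-yne
Conditions: LiC≡CH·H2NCH2CH2NH2 (3 equiv), NaI (0.1 equiv), DMSO/THF (1:1), rt to 40 °C
Reagents that add atoms: lithium acetylide–ethylenediamine complex, [Li]C#C.NCCN
Why: SN2 alkynylation of the unhindered primary chloride by lithium acetylide (iodide-assisted) installs C2' and C3', and the isolated trisubstituted alkenes and the stereocenters have no acidic or electrophilic site for this reagent.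

Step 16
Reactants: 26 2-methylnaphthalene-1,4-dione (menadione)
Product: 27 2-(chloromethyl)-3-methylnaphthalene-1,4-dione
Conditions: aq. HCHO (37%), HCl (gas), AcOH, rt
Reagents that add atoms: formaldehyde, C=O; hydrogen chloride, Cl
Why: Acid-mediated chloromethylation (Blanc-type) can occur only at the single free quinone C–H, C3, and gives the benzylic-type chloride needed for the last coupling.

Step 17
Reactants: 25 (6S,10R,14R,17E,21E,25E)-6,10,14,18,22,26,30-heptamethylhentriaconta-17,21,25-trien-1-yne; 27 2-(chloromethyl)-3-methylnaphthalene-1,4-dione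
Product: 29 2-methyl-3-[(2E,7S,11R,15R,18E,22E,26E)-3,7,11,15,19,23,27,31-octamethyldotriaconta-2,18,22,26-tetraen-1-yl]naphthalene-1,4-dione, via alkenylalane 28 (not isolated)
Conditions: Me3Al (2 equiv), Cp2ZrCl2 (0.25 equiv), ClCH2CH2Cl, 0 °C to rt; volatiles removed in vacuo; then 27 (0.9 equiv), NiCl2(PPh3)2 (5 mol%) pre-reduced with n-BuLi (10 mol%) to zerovalent nickel, THF, 0 °C to rt, dark
Reagents that add atoms: trimethylaluminium, C[Al](C)C
Why: Negishi syn-carboalumination sets the C3' methyl and the E-configured C2'=C3' alkene, and the Ni-catalysed cross-coupling of the alkenylalane with the chloromethylquinone, a reaction type established for allylated para-quinones of the ubiquinone and vitamin K families, should form C1'–C2' with retention while the trisubstituted alkenes and stereocenters stay untouched.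

**Compound list**

1 | (2R)-3-bromo-2-methylpropan-1-ol | OC[C@@H](C)CBr | starting material
2 | (2R)-1-bromo-3-chloro-2-methylpropane | ClC[C@@H](C)CBr | intermediate
3 | (6S)-8-bromo-2,6-dimethyloct-2-ene [(S)-citronellyl bromide] | BrCC[C@@H](C)CCC=C(C)C | starting material
4 | [(3S)-3,7-dimethyloct-6-en-1-yl]magnesium bromide | Br[Mg]CC[C@@H](C)CCC=C(C)C | intermediate
5 | (6R,10S)-11-chloro-2,6,10-trimethylundec-2-ene | ClC[C@@H](C)CCC[C@@H](C)CCC=C(C)C | intermediate
6 | (6R)-8-bromo-2,6-dimethyloct-2-ene [(R)-citronellyl bromide] | BrCC[C@H](C)CCC=C(C)C | starting material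
7 | (4R)-6-bromo-4-methylhexanal | O=CCC[C@@H](C)CCBr | intermediate
8 | (4R)-6-bromo-4-methylhexan-1-ol | OCCC[C@@H](C)CCBr | intermediate
9 | (3R)-1-bromo-6-chloro-3-methylhexane | ClCCC[C@@H](C)CCBr | intermediate
10 | [(2S,6R)-2,6,10-trimethylundec-9-en-1-yl]magnesium chloride | Cl[Mg]C[C@@H](C)CCC[C@@H](C)CCC=C(C)C | intermediate
11 | (6R,10S,14S)-17-chloro-2,6,10,14-tetramethylheptadec-2-ene | ClCCC[C@@H](C)CCC[C@@H](C)CCC[C@@H](C)CCC=C(C)C | intermediate
12 | (4R,8S,12S)-15-chloro-4,8,12-trimethylpentadecanoic acid | ClCCC[C@@H](C)CCC[C@@H](C)CCC[C@@H](C)CCC(=O)O | intermediate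
13 | 1,3-dioxoisoindolin-2-yl (4R,8S,12S)-15-chloro-4,8,12-trimethylpentadecanoate | ClCCC[C@@H](C)CCC[C@@H](C)CCC[C@@H](C)CCC(=O)ON1C(=O)c2ccccc2C1=O | intermediate
14 | (2E)-1-bromo-3,7-dimethylocta-2,6-diene (geranyl bromide) | BrC/C=C(\C)CCC=C(C)C | starting material
15 | trimethyl(prop-1-yn-1-yl)silane | CC#C[Si](C)(C)C | starting material
16 | [3-(trimethylsilyl)prop-2-yn-1-yl]lithium | [Li]CC#C[Si](C)(C)C | intermediate
17 | trimethyl[(5E)-6,10-dimethylundeca-5,9-dien-1-yn-1-yl]silane | C[Si](C)(C)C#CCC/C=C(\C)CCC=C(C)C | intermediate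
18 | (2E,6E)-2,6-dimethyl-11-(trimethylsilyl)undeca-2,6-dien-10-yn-1-ol | C[Si](C)(C)C#CCC/C=C(\C)CC/C=C(\C)CO | intermediate
19 | [(5E,9E)-11-bromo-6,10-dimethylundeca-5,9-dien-1-yn-1-yl]trimethylsilane | C[Si](C)(C)C#CCC/C=C(\C)CC/C=C(\C)CBr | intermediate
20 | trimethyl[(5E,9E)-6,10,14-trimethylpentadeca-5,9-dien-1-yn-1-yl]silane | C[Si](C)(C)C#CCC/C=C(\C)CC/C=C(\C)CCCC(C)C | intermediate
21 | (5E,9E)-6,10,14-trimethylpentadeca-5,9-dien-1-yne | C#CCC/C=C(\C)CC/C=C(\C)CCCC(C)C | intermediate
22 | dimethyl[(1E,5E,9E)-2,6,10,14-tetramethylpentadeca-1,5,9-trien-1-yl]alumane | C[Al](C)/C=C(\C)CC/C=C(\C)CC/C=C(\C)CCCC(C)C | intermediate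
23 | (1E,5E,9E)-1-iodo-2,6,10,14-tetramethylpentadeca-1,5,9-triene | I/C=C(\C)CC/C=C(\C)CC/C=C(\C)CCCC(C)C | intermediate
24 | (6E,10E,14E,18R,22S,26S)-29-chloro-2,6,10,14,18,22,26-heptamethylnonacosa-6,10,14-triene | ClCCC[C@@H](C)CCC[C@@H](C)CCC[C@@H](C)CC/C=C(\C)CC/C=C(\C)CC/C=C(\C)CCCC(C)C | intermediate
25 | (6S,10R,14R,17E,21E,25E)-6,10,14,18,22,26,30-heptamethylhentriaconta-17,21,25-trien-1-yne | C#CCCC[C@@H](C)CCC[C@@H](C)CCC[C@@H](C)CC/C=C(\C)CC/C=C(\C)CC/C=C(\C)CCCC(C)C | intermediate
26 | 2-methylnaphthalene-1,4-dione (menadione) | CC1=CC(=O)c2ccccc2C1=O | starting material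
27 | 2-(chloromethyl)-3-methylnaphthalene-1,4-dione | CC1=C(CCl)C(=O)c2ccccc2C1=O | intermediate
28 | dimethyl[(1E,6S,10R,14R,17E,21E,25E)-2,6,10,14,18,22,26,30-octamethylhentriaconta-1,17,21,25-tetraen-1-yl]alumane | C[Al](C)/C=C(\C)CCC[C@@H](C)CCC[C@@H](C)CCC[C@@H](C)CC/C=C(\C)CC/C=C(\C)CC/C=C(\C)CCCC(C)C | intermediate
29 | 2-methyl-3-[(2E,7S,11R,15R,18E,22E,26E)-3,7,11,15,19,23,27,31-octamethyldotriaconta-2,18,22,26-tetraen-1-yl]naphthalene-1,4-dione | CC1=C(C/C=C(\C)CCC[C@@H](C)CCC[C@@H](C)CCC[C@@H](C)CC/C=C(\C)CC/C=C(\C)CC/C=C(\C)CCCC(C)C)C(=O)c2ccccc2C1=O | target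

**Step count and risks**

Total step count: 17. Longest linear sequence: 9 steps (steps 8–13, then 14, 15 and 17).

Steps most likely to fail:

1. Step 14. Wasteful cathodic reduction of the redox-active ester (protodecarboxylation or dimerisation) or reductive homocoupling of the alkenyl iodide may outrun the cross-coupling, and mass transport of two lipophilic partners in DMF may be poor. The fallback sets out from 13 and 23 and comes back at 24. Iodide 23 would be converted by iodine–lithium exchange (t-BuLi, Et2O, −78 °C) and transmetalation with ZnCl2 into [(1E,5E,9E)-2,6,10,14-tetramethylpentadeca-1,5,9-trien-1-yl]zinc chloride F1. F1 would then be coupled with 13 under thermal catalysis (Ni(acac)2, 2,2'-bipyridine, THF/DMF, rt), the known redox-neutral decarboxylative alkenylation of redox-active esters with alkenylzinc reagents, to give 24 without any electrode process.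

2. Step 9. Site selectivity between the terminal and the internal trisubstituted alkene may be incomplete, over-oxidation to the enal may occur and conversion may stall. The fallback sets out from 17 and comes back at 18, replacing allylic C–H oxidation by degradation and re-olefination. Terminal-selective bromohydrin formation (N-bromosuccinimide, THF/H2O, 0 °C) would give (6E)-3-bromo-2,6-dimethyl-11-(trimethylsilyl)undec-6-en-10-yn-2-ol F2, and DBU would close it to the terminal epoxide trimethyl[(5E)-8-(3,3-dimethyloxiran-2-yl)-6-methyloct-5-en-1-yn-1-yl]silane F3. HIO4 in aqueous THF would cleave F3 to (4E)-4-methyl-9-(trimethylsilyl)non-4-en-8-ynal F4. E-selective Wittig olefination with Ph3P=C(CH3)CO2Et would give ethyl (2E,6E)-2,6-dimethyl-11-(trimethylsilyl)undeca-2,6-dien-10-ynoate F5, and i-Bu2AlH reduction (CH2Cl2, −78 °C) would give 18.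

3. Step 17. Residual organoaluminium species may reduce or add to the quinone carbonyls, or electron transfer from low-valent nickel may consume the quinone before C–C coupling. The fallback sets out from 26 (with 25) and comes back at 29, carrying the ring system as a protected hydroquinone. Reductive methylation of 26 (Na2S2O4, then Me2SO4, KOH) would give 1,4-dimethoxy-2-methylnaphthalene F6, and chloromethylation (paraformaldehyde, HCl, AcOH) would give 2-(chloromethyl)-1,4-dimethoxy-3-methylnaphthalene F7. The same Ni-catalysed coupling with alkenylalane 28, made from 25 as in step 17, would give 1,4-dimethoxy-2-methyl-3-[(2E,7S,11R,15R,18E,22E,26E)-3,7,11,15,19,23,27,31-octamethyldotriaconta-2,18,22,26-tetraen-1-yl]naphthalene F8. Oxidative demethylation with (NH4)2Ce(NO3)6 (MeCN/H2O, 0 °C) would then release 29.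

Further compounds
F1 | step 14 | [(1E,5E,9E)-2,6,10,14-tetramethylpentadeca-1,5,9-trien-1-yl]zinc chloride | Cl[Zn]/C=C(\C)CC/C=C(\C)CC/C=C(\C)CCCC(C)C
F2 | step 9 | (6E)-3-bromo-2,6-dimethyl-11-(trimethylsilyl)undec-6-en-10-yn-2-ol (racemic at C3) | C[Si](C)(C)C#CCC/C=C(\C)CCC(Br)C(C)(C)O
F3 | step 9 | trimethyl[(5E)-8-(3,3-dimethyloxiran-2-yl)-6-methyloct-5-en-1-yn-1-yl]silane (racemic) | C[Si](C)(C)C#CCC/C=C(\C)CCC1OC1(C)C
F4 | step 9 | (4E)-4-methyl-9-(trimethylsilyl)non-4-en-8-ynal | C[Si](C)(C)C#CCC/C=C(\C)CCC=O
F5 | step 9 | ethyl (2E,6E)-2,6-dimethyl-11-(trimethylsilyl)undeca-2,6-dien-10-ynoate | C[Si](C)(C)C#CCC/C=C(\C)CC/C=C(\C)C(=O)OCC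
F6 | step 17 | 1,4-dimethoxy-2-methylnaphthalene | COc1c(C)cc(OC)c2ccccc12
F7 | step 17 | 2-(chloromethyl)-1,4-dimethoxy-3-methylnaphthalene | COc1c(C)c(CCl)c(OC)c2ccccc12
F8 | step 17 | 1,4-dimethoxy-2-methyl-3-[(2E,7S,11R,15R,18E,22E,26E)-3,7,11,15,19,23,27,31-octamethyldotriaconta-2,18,22,26-tetraen-1-yl]naphthalene | COc1c(C)c(C/C=C(\C)CCC[C@@H](C)CCC[C@@H](C)CCC[C@@H](C)CC/C=C(\C)CC/C=C(\C)CC/C=C(\C)CCCC(C)C)c(OC)c2ccccc12
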